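At early times the two routes out of L can be read from one reading: on my picture the J gained per D gained is proportional to x, the fraction of L still free, and the first summer reading gives J 35.4 % against D 18.8 % while x averages 0.722. That yields 13.0 M⁻¹, my selectivity factor per unit charge: J gained per D gained at x of one, divided by the starting concentration of L. Times the charge it gives r, where r of one is the symmetric case, both routes using L equally at the start. Integrating with x taken to zero leaves J = 1 − ln(1 + r)/r, counting D and Q as the remainder.

| flask | L | remark | time |
|---|---|---|---|
| summer | 0.20 M | run made earlier |  |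
| autumn | 0.30 M | run made earlier |  |
| flask | 0.40 M |  | 5.0 h |

| run | time / h | L / % | J / % | Q / % | D / % |
|---|---|---|---|---|---|
| summer | 0.500 | 44.3 | 35.4 | 0 | 18.8 |
| summer | 1.33 | 18.4 | 45.9 | 0.4 | 32.6 |
| summer | 2.50 | 8.4 | 49.6 | 1.7 | 40.0 |
| summer | 4.00 | 3.3 | 50.1 | 3.8 | 42.8 |
| autumn | 0.333 | 48.5 | 36.9 | 0 | 14.0 |
| autumn | 0.667 | 30.2 | 48.9 | 0.4 | 20.8 |
| autumn | 1.50 | 13.2 | 55.9 | 0.4 | 29.3 |
| autumn | 4.00 | 2.9 | 58.6 | 3.7 | 36.2 |

(readings scatter by 0.5 percentage points)

- percent here means L units held: one J counts as two
- a reading or a percentage of D counts all its forms, free or not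
- a reading or a percentage of L is of its free form alone

- the species in which most of what was charged as L, at 5.0 h sits (J / Q / L / D)
- the largest share itself, whichever of these holds it, in percent of the L charged

For the flask, r is 5.22, so J is 65.0 %. The weak link is one reading stretched across charges, so I test it on last readings, where x, 3.3 % in summer, lies far below that run's 1/r of 38.3 %, the x at which on my picture the two routes use L equally. The rule gives 50.8 % in summer against 50.1 % read, and 59.3 % in autumn against 58.6 % read. Both run high, by 0.72 percentage points on average, so I take that off and commit to J at 64.3 %.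

The forecast says J at 64 %, from 60.5 % to 66.5 %, on a ratio that “scales with concentration”; my figure lies inside that range.

The flask gives J at 64.3 %, with D at 30.8 %, so the forecast stands.

    2 L → J (k = 3.80 M⁻¹ h⁻¹)
    Z ⇌ D, rate k2*(cs2 - [D]) while solid is left; crystals form when [D] > cs2 (solubility = 0.270 M, k = 9.60 h⁻¹)
    L + D ⇌ E, settled at all times (K = 0.870 M⁻¹)
    L → D (k = 0.580 h⁻¹)
    D → Q (k = 0.0290 h⁻¹)

In this flask the step from L to D uses 0.19 of what the step to J uses just after the start and 0.67 at 0.579 h. Half of its turnover up to 5.0 h is done by 0.179 h in the step to J, sooner than the 0.579 h of the step to D. For the neighbour at 0.10 M, r is 1.30, near the symmetric case, and the rule less its correction gives J 35.2 %. That neighbour computes to J 35.7 % and D 55.2 %, so there D holds most.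

The earlier runs and the new flask are simulated for an exercise; scatter was added.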